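The constants used here stand for no real mixture; what happens was integrated by code.

Over 4.0 h, ending at 5 °C, these flasks share their charges and differ in when partner or second substrate goes in, and in how cold they start.

| setting | south | north | east | south-west | north-east | south-east |
|---|---|---|---|---|---|---|
| starting material | 0.80 M | 0.80 M | 0.80 M | 0.80 M | 0.80 M | 0.80 M |
| partner | 0.400 M | 0.400 M (fed, over 5.0 min) | 0.400 M (fed, over 50 min) | 0.400 M | 0.400 M | 0.400 M |
| second substrate | 0.400 M | 0.400 M | 0.400 M | 0.400 M | 0.400 M (in portions, 3, over 50 min) | 0.400 M (fed, over 50 min) |
| protic impurity | 0.800 M | 0.800 M | 0.800 M | 0.800 M | 0.800 M | 0.800 M |
| free catalyst | 1.6 mM | 1.6 mM | 1.6 mM | 1.6 mM | 1.6 mM | 1.6 mM |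
| temperature | 5 °C | 5 °C | 5 °C |  | 5 °C |  |
| time | 4.0 h | 4.0 h | 4.0 h | 4.0 h | 4.0 h | 4.0 h |
| remark | everything together at the start | all else is in the flask from the start; the feed brings no volume worth counting | all else is in the flask from the start; the feed brings no volume worth counting | everything together at the start at −15 °C, warmed to 5 °C at 50 min | first portion at the start, last at 50 min | the addition at −15 °C, then warmed to 5 °C; the feed brings no volume worth counting |

    starting material + partner + free catalyst → free catalyst + target (k1 = 3300 M⁻² h⁻¹, Ea1 = 48.0 kJ mol⁻¹)
    second substrate + partner + free catalyst → free catalyst + second product (k2 = 19000 M⁻² h⁻¹, Ea2 = 44.0 kJ mol⁻¹)
    2 free catalyst → spent catalyst (k3 = 32.4 M⁻¹ h⁻¹, Ea3 = 64.0 kJ mol⁻¹)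
    partner + protic impurity → quenched reagent (k4 = 0.263 M⁻¹ h⁻¹, Ea4 = 71.0 kJ mol⁻¹)
    (constants at 5 °C)

1. the flask that comes out highest in amount of target, in percent of the starting material charged, or "all alike" when all lie within 1.5 percentage points (south / north / east / south-west / north-east / south-east / all alike)
2. target at the end, in percent of the starting material charged, south
3. target at the end, in percent of the starting material charged, north
4. target at the end, in percent of the starting material charged, east
5. target at the end, in percent of the starting material charged, south-west
6. target at the end, in percent of the starting material charged, north-east
7. target at the end, in percent of the starting material charged, south-east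

- a doubled species enters its step squared and goes two at a time
- at 5 °C the constants are as listed, elsewhere as the activation energies make them

Partner and free catalyst stand in both productive steps, so they cancel when I divide the two rates: second product forms over target forms as 5.76 times second substrate over starting material. That constant of the second step over the first, the selectivity factor, is what I carry. It follows that, at one temperature and with both substrates in the flask from the start, the logarithm of the fraction of second substrate left is the factor times that of starting material, whatever the course of partner.

In south, target starts rising at 1.69 M h⁻¹ and second product at 4.86 M h⁻¹, a ratio of 2.88. Partner, the limiting reagent, has a first half-life of 2.54 min, far shorter than the 9.65 h of free catalyst, so I hold the catalyst at its charge through the knee. The level comes from the balance, with the protic impurity left aside for now: partner charged equals starting material used plus second substrate used.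

Trying 0.5 of the second substrate left in south gives 88.7% of starting material left. Feeding that through the balance gives 77.3%. Their mean, 83.0%, fits the balance with 34.1% of second substrate left. At that knee of south the ratio is still 1.18, above one, so by my reckoning the two rates do not cross there.

The protic impurity is the small correction. In south, with the catalyst held at its charge, its quenching of partner runs at 1.28% of the two productive steps together at the start and 2.75% at the knee, and I take the mean of these two, 2.02%. Charging that loss at the knee's split gives south 16.6% of target, in percent of the starting material charged.

The ratio holds no partner, so I give north and east that same level. Cooling favours the second step, since its activation energy is lower, and at −15 °C the factor becomes 6.58. Taking that factor for the whole of the partner and leaving the protic impurity out, I put south-west near 15.8%.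

In north-east the ratio starts at 0.960, lower than in south. The half-life of partner in north-east on starting material by itself, as charged, 9.85 min, is shorter than the 25.0 min between portions. So I put north-east above the flasks I reckoned. The rule does not tell how much partner meets each portion, however, so my reckoning stops without a number there or for south-east.

The forecast gives 16.6% for south, 16.6% for north, 16.5% for east, 16% for south-west, 29.8% for north-east and 23% for south-east, with north-east first, on the ground that “the portioned charge does best because the partner is nearly gone before the last portion arrives”.

The simulation gives 16.6%, 16.6%, 16.6%, 15.9%, 30.3% and 22.8% in that order, with north-east highest.

In south the logarithm of the second substrate left, 35.1%, over that of the starting material left, 83.4%, is 5.77 against the 5.76 reckoned from the constants, and east holds the same 35% of second substrate with a dosing time of 14 lifetimes of partner against everything charged. In the neighbour of south-west charged with 1.0 M of second substrate, target ends at 6.31% with 65% of second substrate left, and the same logarithms give 6.61 against the cold factor of 6.58.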